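The disconnection on which everything rests is the O1–C6 bond of the 2-methoxy-4-pyranone ring (O1, C2–OMe, C3–Me, C4=O, C5, C6 bearing side chain C1'–C11'), which unfolds the heterocycle into an open-chain methyl 3-oxoalk-4-ynoate. The key step exploits the ester carbonyl oxygen (future O1), poised for six-membered closure onto the ynone β carbon (future C6): a gold-catalysed 6-endo-dig cycloisomerisation builds the ring with C2–OMe, C3–Me and the C4 carbonyl in place in one operation. Its precursor, methyl (2RS,15S)-15-acetoxy-2-methyl-3-oxohexadec-4-ynoate, already holds the complete (S)-acetoxy side chain, assembled from dec-1-yne, (S)-propylene oxide (the sole source of chirality) and methyl propanoate. The C5 methyl follows by iodination and Suzuki–Miyaura methylation.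

Key step: step 9

Remark: the aldol adduct and the three β-keto esters after it are carried as mixtures of epimers at the centres next to the ester; the oxidation and the ring closure erase these centres, so only the centre from (S)-propylene oxide has to be controlled.

Step 1
Reactants: 1 dec-1-yne; 2 (S)-propylene oxide
Product: 4 (S)-tridec-4-yn-2-ol, via lithium dec-1-yn-1-ide 3 (not isolated)
Conditions: n-BuLi, THF, −78 °C; BF3·OEt2, then 2, −78 °C; H2O quench
Reagents that add atoms: none
Why: BF3-assisted SN2 opening of the epoxide by the lithium acetylide occurs at the unsubstituted CH2, so the C–O bond of the stereocentre is never broken and the (S) configuration is carried over unchanged.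

Step 2
Reactants: 4 (S)-tridec-4-yn-2-ol
Product: 5 (S)-tridec-12-yn-2-ol
Conditions: KH, H2N(CH2)3NH2 (forms KNH(CH2)3NH2), 0 °C → rt; H2O quench
Reagents that add atoms: none
Why: In this alkyne zipper reaction the potassium amide moves the triple bond by repeated propargyl–allenyl proton shifts down the unbranched chain (the C2 alkoxide blocks the other direction) until the terminal acetylide is trapped, and the carbinol centre, which only carries an alkoxide, should keep its (S) configuration.

Step 3
Reactants: 5 (S)-tridec-12-yn-2-ol
Product: 6 (S)-tert-butyldimethyl(tridec-12-yn-2-yloxy)silane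
Conditions: TBSCl, imidazole, DMF, rt
Reagents that add atoms: tert-butyldimethylsilyl chloride, CC(C)(C)[Si](C)(C)Cl
Why: Imidazole-promoted O-silylation of the only hydroxyl group masks it against the organolithium and enolate chemistry that follows, with retention because only the O–H bond reacts.

Step 4
Reactants: 6 (S)-tert-butyldimethyl(tridec-12-yn-2-yloxy)silane
Product: 8 (S)-13-[(tert-butyldimethylsilyl)oxy]tetradec-2-ynal, via lithium acetylide 7 (not isolated)
Conditions: n-BuLi, THF, −78 °C; DMF, −78 → 0 °C; inverse quench into aq. KH2PO4
Reagents that add atoms: N,N-dimethylformamide, CN(C)C=O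
Why: Formylation of the lithium acetylide with DMF gives a hemiaminal alkoxide that is stable until the buffered inverse quench, which releases the ynal at a pH where the liberated dimethylamine is protonated and cannot add to it.

Step 5
Reactants: 8 (S)-13-[(tert-butyldimethylsilyl)oxy]tetradec-2-ynal; 9 methyl propanoate
Product: 11 methyl (15S)-15-[(tert-butyldimethylsilyl)oxy]-3-hydroxy-2-methylhexadec-4-ynoate, via lithium enolate 10 (not isolated)
Conditions: LDA, THF, −78 °C (9, then 8); AcOH quench, −78 °C
Reagents that add atoms: none
Why: This aldol addition of a preformed lithium ester enolate goes 1,2 to the unhindered ynal carbonyl at −78 °C; the new centres at C2 and C3 are left uncontrolled as a diastereomer mixture because both are erased later.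

Step 6
Reactants: 11 methyl (15S)-15-[(tert-butyldimethylsilyl)oxy]-3-hydroxy-2-methylhexadec-4-ynoate
Product: 12 methyl (2RS,15S)-15-[(tert-butyldimethylsilyl)oxy]-2-methyl-3-oxohexadec-4-ynoate
Conditions: Dess–Martin periodinane, CH2Cl2, 0 °C → rt
Reagents that add atoms: none
Why: Dess–Martin oxidation of the propargylic secondary alcohol under neutral, non-aqueous conditions gives the ynone β-keto ester without touching the silyl ether or the alkyne, and it removes the C3 centre.

Step 7
Reactants: 12 methyl (2RS,15S)-15-[(tert-butyldimethylsilyl)oxy]-2-methyl-3-oxohexadec-4-ynoate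
Product: 13 methyl (2RS,15S)-15-hydroxy-2-methyl-3-oxohexadec-4-ynoate
Conditions: HF (48% aq.), MeCN, 0 °C → rt
Reagents that add atoms: none
Why: Desilylation with weakly acidic HF, driven by the strong Si–F bond, avoids the basic fluoride sources that would attack the ynone or the enolisable β-keto ester, and it leaves the carbinol C–O bond and its (S) configuration intact.

Step 8
Reactants: 13 methyl (2RS,15S)-15-hydroxy-2-methyl-3-oxohexadec-4-ynoate
Product: 14 methyl (2RS,15S)-15-acetoxy-2-methyl-3-oxohexadec-4-ynoate
Conditions: Ac2O, pyridine, CH2Cl2, 0 °C → rt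
Reagents that add atoms: acetic anhydride, CC(=O)OC(C)=O
Why: O-Acetylation (nucleophilic acyl substitution) of the only free hydroxyl group proceeds with retention, and at low temperature without a stronger nucleophilic catalyst pyridine should leave the ynone and the hindered 2-methyl β-keto ester alone.

Step 9
Reactants: 14 methyl (2RS,15S)-15-acetoxy-2-methyl-3-oxohexadec-4-ynoate
Product: 15 (S)-11-(6-methoxy-5-methyl-4-oxo-4H-pyran-2-yl)undecan-2-yl acetate
Conditions: Ph3PAuNTf2 (5 mol%), CH2Cl2, rt
Reagents that add atoms: none
Why: The cationic monovalent gold centre of Ph3PAuNTf2 binds the C4≡C5 alkyne of 14 as a π-acid, and the ester carbonyl oxygen adds anti to gold at chain C5, the ynone β carbon, which forms the O1–C6 ring bond and a vinylgold 2-methoxy oxocarbenium ion; loss of the acidic proton between the two carbonyl carbons (chain C2, ring C3) and protodeauration at ring C5 then release the neutral 2-methoxy-4-pyranone and the catalyst, so the step is a pure isomerisation. The closest known reaction type is the gold-catalysed cycloisomerisation of 3-oxoalk-4-ynoate esters to 4-hydroxy-2-pyranones or 2-alkoxy-4-pyranones. The one ring is closed in the 6-endo-dig mode by an oxygen nucleophile. No stereocentre is created: the epimeric chain C2 becomes the sp2 ring carbon C3, and the remote (S)-acetoxy carbon is not involved. The step needs 6-endo over 5-exo attack, which the ynone polarisation secures because chain C5 is the electron-poor β carbon, and it needs the methyl ether to survive, which the methyl ester secures because, unlike a tert-butyl ester, it cannot shed its alkyl group as a cation, so deprotonation is the only exit from the oxocarbenium ion.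

Step 10
Reactants: 15 (S)-11-(6-methoxy-5-methyl-4-oxo-4H-pyran-2-yl)undecan-2-yl acetate
Product: 16 (S)-11-(3-iodo-6-methoxy-5-methyl-4-oxo-4H-pyran-2-yl)undecan-2-yl acetate
Conditions: NIS, TFA (cat.), MeCN, rt, dark
Reagents that add atoms: N-iodosuccinimide, O=C1CCC(=O)N1I
Why: Ring C5 is the only ring CH and the nucleophilic α carbon of the vinylogous ester O1–C6=C5–C4=O, so electrophilic iodination of the 4-pyranone with acid-activated NIS should occur there alone, and neither the acetate nor the stereocentre is affected.

Step 11
Reactants: 16 (S)-11-(3-iodo-6-methoxy-5-methyl-4-oxo-4H-pyran-2-yl)undecan-2-yl acetate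
Product: 17 (S)-11-(6-methoxy-3,5-dimethyl-4-oxo-4H-pyran-2-yl)undecan-2-yl acetate
Conditions: trimethylboroxine, Pd(PPh3)4 (10 mol%), K2CO3, 1,4-dioxane (anhydrous), 100 °C
Reagents that add atoms: trimethylboroxine, CB1OB(C)OB(C)O1
Why: In this Suzuki–Miyaura methylation zerovalent palladium inserts into the C5–I bond of the α-iodoenone-type pyranone, carbonate-assisted methyl transfer from boron and reductive elimination give the C5–CH3 bond, and the anhydrous medium should spare the acetate.

Compound list
1 | dec-1-yne | C#CCCCCCCCC | starting material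
2 | (S)-propylene oxide, (S)-2-methyloxirane | C[C@H]1CO1 | starting material
3 | lithium dec-1-yn-1-ide (not isolated) | [Li]C#CCCCCCCCC | intermediate
4 | (S)-tridec-4-yn-2-ol | C[C@H](O)CC#CCCCCCCCC | intermediate
5 | (S)-tridec-12-yn-2-ol | C#CCCCCCCCCC[C@H](C)O | intermediate
6 | (S)-tert-butyldimethyl(tridec-12-yn-2-yloxy)silane | C#CCCCCCCCCC[C@H](C)O[Si](C)(C)C(C)(C)C | intermediate
7 | lithium (12S)-12-[(tert-butyldimethylsilyl)oxy]tridec-1-yn-1-ide (not isolated) | [Li]C#CCCCCCCCCC[C@H](C)O[Si](C)(C)C(C)(C)C | intermediate
8 | (S)-13-[(tert-butyldimethylsilyl)oxy]tetradec-2-ynal | O=CC#CCCCCCCCCC[C@H](C)O[Si](C)(C)C(C)(C)C | intermediate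
9 | methyl propanoate | CCC(=O)OC | starting material
10 | lithium enolate of methyl propanoate, lithium (Z)-1-methoxyprop-1-en-1-olate (not isolated) | C/C=C(\OC)O[Li] | intermediate
11 | methyl (15S)-15-[(tert-butyldimethylsilyl)oxy]-3-hydroxy-2-methylhexadec-4-ynoate, diastereomer mixture at C2 and C3 | COC(=O)C(C)C(O)C#CCCCCCCCCC[C@H](C)O[Si](C)(C)C(C)(C)C | intermediate
12 | methyl (2RS,15S)-15-[(tert-butyldimethylsilyl)oxy]-2-methyl-3-oxohexadec-4-ynoate | COC(=O)C(C)C(=O)C#CCCCCCCCCC[C@H](C)O[Si](C)(C)C(C)(C)C | intermediate
13 | methyl (2RS,15S)-15-hydroxy-2-methyl-3-oxohexadec-4-ynoate | COC(=O)C(C)C(=O)C#CCCCCCCCCC[C@H](C)O | intermediate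
14 | methyl (2RS,15S)-15-acetoxy-2-methyl-3-oxohexadec-4-ynoate | COC(=O)C(C)C(=O)C#CCCCCCCCCC[C@H](C)OC(C)=O | intermediate
15 | (S)-11-(6-methoxy-5-methyl-4-oxo-4H-pyran-2-yl)undecan-2-yl acetate | COc1oc(CCCCCCCCC[C@H](C)OC(C)=O)cc(=O)c1C | intermediate
16 | (S)-11-(3-iodo-6-methoxy-5-methyl-4-oxo-4H-pyran-2-yl)undecan-2-yl acetate | COc1oc(CCCCCCCCC[C@H](C)OC(C)=O)c(I)c(=O)c1C | intermediate
17 | (S)-11-(6-methoxy-3,5-dimethyl-4-oxo-4H-pyran-2-yl)undecan-2-yl acetate | COc1oc(CCCCCCCCC[C@H](C)OC(C)=O)c(C)c(=O)c1C | target

Total step count: 11 steps.
Longest linear sequence: 11 steps (from 1 to 17; 2 enters in step 1 and 9 in step 5).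

Steps most likely to fail

Step 9. The ring closure may stall if the enolised β-keto ester ties up the cationic gold centre. It may also leak to the 4-hydroxy-2-pyranone if traces of water demethylate the oxocarbenium ion. The fallback sets out from 14 and comes back to the route at 15, and it makes the ring by the classical triketide sequence instead of alkyne activation. Diethylamine is added across the ynone of 14 in THF at 0 °C to give the enaminone methyl (2RS,4E,15S)-15-acetoxy-5-(diethylamino)-2-methyl-3-oxohexadec-4-enoate F1. Dilute aqueous acetic acid hydrolyses it to the diketo ester methyl (2RS,15S)-15-acetoxy-2-methyl-3,5-dioxohexadecanoate F2. DBU in toluene should lactonise F2 with loss of methanol to the 4-hydroxy-2-pyranone (S)-11-(4-hydroxy-5-methyl-6-oxo-6H-pyran-2-yl)undecan-2-yl acetate F3. Methyl triflate in CH2Cl2 then methylates the lactone carbonyl oxygen of F3, and loss of the hydroxyl proton gives 15.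

Step 8. During the acetylation the amine base may add to the ynone, acetylate the enol of the β-keto ester, or trigger an uncontrolled base-induced ring closure. The fallback sets out from 12 and comes back at 15, and it moves the silyl-to-acetate exchange behind the ring closure, onto the robust pyranone. Ph3PAuNTf2 in CH2Cl2 should convert the silyl ether 12 into (S)-6-{10-[(tert-butyldimethylsilyl)oxy]undecyl}-2-methoxy-3-methyl-4H-pyran-4-one F4. Aqueous HF in MeCN frees the alcohol (S)-6-(10-hydroxyundecyl)-2-methoxy-3-methyl-4H-pyran-4-one F5. Ac2O with pyridine and DMAP then acetylates F5 to give 15.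

Step 11. Methyl transfer from boron to the hindered C5–palladium centre may be slow, which leads to protodeiodination, and carbonate at 100 °C may strip the acetate. The fallback sets out from 16 and comes back at 17. It replaces the boron reagent by an organozinc methyl donor in a base-free Negishi coupling: a commercial MeZnCl solution with Pd(PPh3)4 in THF at 50 °C. Transmetalation from zinc needs no base and runs at lower temperature, and MeZnCl adds neither to the acetate nor to the pyranone carbonyl. No new compound arises on this way (F0).

Further compounds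
F1 | step 9 | methyl (2RS,4E,15S)-15-acetoxy-5-(diethylamino)-2-methyl-3-oxohexadec-4-enoate | COC(=O)C(C)C(=O)/C=C(/N(CC)CC)CCCCCCCCC[C@H](C)OC(C)=O
F2 | step 9 | methyl (2RS,15S)-15-acetoxy-2-methyl-3,5-dioxohexadecanoate | COC(=O)C(C)C(=O)CC(=O)CCCCCCCCC[C@H](C)OC(C)=O
F3 | step 9 | (S)-11-(4-hydroxy-5-methyl-6-oxo-6H-pyran-2-yl)undecan-2-yl acetate | O=c1oc(CCCCCCCCC[C@H](C)OC(C)=O)cc(O)c1C
F4 | step 8 | (S)-6-{10-[(tert-butyldimethylsilyl)oxy]undecyl}-2-methoxy-3-methyl-4H-pyran-4-one | COc1oc(CCCCCCCCC[C@H](C)O[Si](C)(C)C(C)(C)C)cc(=O)c1C
F5 | step 8 | (S)-6-(10-hydroxyundecyl)-2-methoxy-3-methyl-4H-pyran-4-one | COc1oc(CCCCCCCCC[C@H](C)O)cc(=O)c1C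
F0 | step 11 | none | none
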